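## Analysis of the target

The target 21 is a cyclobutane whose four ring carbons are all substituted methines; there is no other carbocycle. Going round the ring, Ca and Cd each carry a 2-aminoimidazole bonded through its C4(5), and Cb and Cc each carry a CH2–NH–C(=O) arm ending in a pyrrol-2-yl ring. All four ring carbons are stereocentres, every vicinal pair is trans, and the molecule has a C2 axis through the midpoints of the Ca–Cd and Cb–Cc bonds; the configuration is (1R,2R,3S,4S) with Cb = C1, Cc = C2, Cd = C3, Ca = C4. The sensitive groups are the two basic, polar, oxidisable and metal-binding 2-aminoimidazoles, the two electron-rich N–H pyrroles and the two secondary amides. The difficulty is to make a strained ring with four contiguous stereocentres as one enantiomer: the all-trans array is the thermodynamic one, but a ring carrying four equivalent epimerisable groups would be achiral, so one carbon has to be held fixed while the others settle. The strategy rests on two adjacencies: Cb and Cc each bear one carbon, which is what remains when a ring C=C fused across Cb–Cc is cleaved, and Ca and Cd each bear a carbon at the carboxyl oxidation level (imidazole C4(5)), which together are a cyclic anhydride. A cyclobutane fused on one edge to a cyclobutene and on the opposite edge to an anhydride is the photochemical valence isomer of a dihydrophthalic anhydride.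

## Retrosynthetic reasoning

Imidazole rings. Both 2-aminoimidazoles of 21 are cut at N1–C2, C2–N3 and N3–C4, which leads back to the bis(aminomethyl ketone) salt 20. The ketone carbon becomes imidazole C4(5), so Ca and Cd only need to carry carboxyl-derived carbons. The basic heterocycles are made last so that no earlier step has to tolerate them. The forward step must condense each amine with a one-carbon, two-nitrogen electrophile and cyclodehydrate, twice, without epimerising Ca or Cd out of the all-trans array.

Aminomethyl ketones. 20 is traced through the diformylamide 19 to the bis(chloromethyl ketone) 18 (C–N cut), and 18 through the diazoketone 17 and the mixed anhydride 16 to the diacid 15 (cut between the carbonyl carbon and the new CH2). This one-carbon homologation is chosen because it starts from plain carboxyl groups and tolerates secondary amides and N–H pyrroles.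

Amide and arm nitrogen. 15 comes from the diester 14, whose two amide N–C(=O) bonds are cut to the diamine salt 12 and two molecules of the acyl donor 13. The CH2–N bonds of 12 are cut through the dibenzylamine 11 to the dialdehyde 10. A secondary amine is used in the forward direction so that neither cyclisation onto the second aldehyde nor lactam formation with the esters can occur.

Ring C=C. The two formyl carbons of 10 are reconnected as a double bond. 10 is the epimer of the cis-dialdehyde 9, which comes through the ozonide 8 from the cyclobutene 7. Cleavage delivers Cb and Cc at the aldehyde level but cis, so the forward step has to invert one formyl-bearing carbon; the all-trans isomer is the only one without a cis-vicinal pair.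

Relative and absolute configuration at Ca and Cd. The trans diester 7 comes from the trans hemiester 6, which is the C3 epimer of the cis hemiester 5, and 5 is one of the two methanolysis products of the meso anhydride 4. The choice of carbonyl opened fixes the absolute sense. The carboxylate-bearing carbon cannot enolise under alkoxide, so only the ester-bearing carbon inverts. This is the step that makes a C2-symmetric chiral product out of a meso ring.

Key disconnection. In 4 the Cb–Cc bond is cut, which opens the bicyclo[2.2.0]hexene to the cyclohexadiene of cis-1,2-dihydrophthalic anhydride 3. One bond gives the cyclobutane with all four substituent carbons in place. The forward reaction must close the diene termini on each other and not open the six-membered ring.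

Precursor. 3 is the anhydride of the dihydro diacid 2, which is the 1,2-reduction product of phthalic acid 1. These are two routine steps, so the risk sits in the photochemical step.

## Alternatives that were turned down

Alternative 1: Bicyclobutane formation and strain-release heteroarylation. The ring is cut at Cb–Ca and across the ring at Cb–Cd. In the forward sense the diazoester A2 would lose nitrogen on Rh2(S-NTTL)4, and the rhodium carbene would add intramolecularly to the E-alkene three atoms away to give the bicyclo[1.1.0]butane A1; a second heteroaryl nucleophile would then open the central bond.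
- For: enantiocontrol is catalytic, the heteroaryl rings arrive intact, and the four-membered ring is reached in very few steps. On these three points it is stronger than the chosen route, which uses a stoichiometric (recoverable) alkaloid and builds the heterocycles from carboxyl groups.
- Against: A2 already has a stereocentre next to the carbene carbon, so catalyst and substrate control must agree. The basic imidazole nitrogen can occupy the axial sites of the dirhodium catalyst. The benzylic ether C–H bonds sit where 1,5-insertion to a tetrahydrofuran competes with cyclopropanation. The strain-release addition would need to control the face of attack and the protonation of the resulting enolate on a doubly substituted bicyclobutane. Both imidazoles would still need an amino group at C2, and both one-carbon arms would still need nitrogen.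
- Comparison: several unproven selectivities are stacked at the front. The chosen route has a ring-forming step with no selectivity question (meso to meso) and a two-directional end-game.

Alternative 2: Twofold directed C–H heteroarylation. The two bonds from Ca and Cd to imidazole C4 are cut. In the forward sense the trans bis(8-aminoquinoline) amide A4 would be arylated at both ring CH2 groups by the iodoimidazole A5 under Pd(OAc)2 and AgOAc, which gives A3.
- For: the ring is bought, not made, and cis-selective palladation next to the directing amide is dependable. This is the most convergent of the four plans and is stronger than the chosen route in step count to a tetrasubstituted ring.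
- Against: in A3 each heteroaryl is cis to its neighbouring amide, so both amide-bearing carbons must be inverted afterwards, by enolising hindered secondary amides. A5 is an N-heteroaryl iodide that can bind divalent palladium and silver through N3, and its sulfonyl group is labile under the conditions. A4 has two bidentate auxiliaries that can sequester the metal together. Two auxiliaries must be removed, two amides reduced to CH2N and two imidazoles aminated at C2.
- Comparison: the plan leans on the substrate class for which this coupling is weakest. The chosen route keeps all metal catalysis away from basic heterocycles and gets the all-trans array from equilibration at activated carbons only.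

Alternative 3: Cyclohexene cleavage and oxidative bis-enolate closure. The Ca–Cd bond is cut. In the forward sense the adipate A7 (from oxidative cleavage of the cyclohexene A8) would be deprotonated twice and the dienolate oxidised with I2 or CuBr2, so that its two α-carbons couple to give the cyclobutane A6.
- For: the two arm-bearing stereocentres come from a trans-disubstituted cyclohexene available as one enantiomer by dependable cycloaddition chemistry. The ester-bearing carbons are epimerisable to all-trans. No photoreactor or ozone is needed and the arms are at the robust ether level. On early absolute control and on scalability this plan is stronger than the chosen one.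
- Against: the ring closure has to build the full cyclobutane strain in a coupling that competes with intermolecular coupling, with α-iodination that does not close, and with Dieckmann condensation of the mono-enolate to a five-membered ketoester. The benzyl ethers then need deprotection, activation and displacement before nitrogen is in place.
- Comparison: the ring-forming event is uphill and has bimolecular competitors. In the chosen route the strain is paid by a photon in a unimolecular closure, and the arms come out as aldehydes that take nitrogen directly.

Key step: step 3

Assumption: in step 3 the new ring is taken to fold away from the anhydride, so that 4 is the anti isomer; the opposite fold would at most change which pseudoenantiomeric alkaloid is needed in step 4, because both series meet at 7.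

Assumption: quinine is taken to direct methanol to the carbonyl on the (R)-configured ring carbon of 4, giving 5 as drawn; if the sense on this ring system is the opposite, quinidine is used and nothing else changes.

## Route

Step 1
Reactants: 1 phthalic acid
Product: 2 trans-1,2-dihydrophthalic acid (racemic)
Conditions: 3% Na(Hg), NaOAc, AcOH, H2O, 0–5 °C; then H2SO4 (aq)
Reagents that add atoms: none
Why: Dissolving-metal 1,2-reduction of the phthalate dianion in buffered water; protonation of the dienolate gives the trans diacid, which crystallises on acidification. The stereochemistry is irrelevant because step 2 equilibrates it.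

Step 2
Reactants: 2 trans-1,2-dihydrophthalic acid
Product: 3 cis-1,2-dihydrophthalic anhydride (meso)
Conditions: Ac2O, 100 °C, short reaction time
Reagents that add atoms: none
Why: Mixed-anhydride formation makes the doubly allylic α-hydrogen acidic enough to epimerise, and only the cis diacid can close to a five-membered anhydride, so the equilibrium drains to 3. Short heating limits double-bond migration and aromatisation.

Step 3
Reactants: 3 cis-1,2-dihydrophthalic anhydride
Product: 4 bicyclo[2.2.0]hex-5-ene-2,3-dicarboxylic anhydride (meso, anhydride anti to the cyclobutene)
Conditions: hν (medium-pressure mercury lamp, Vycor filter), Et2O, 0–10 °C, N2, to partial conversion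
Reagents that add atoms: none
Why: Excitation of the s-cis diene is followed by disrotatory 4π-electrocyclisation, the photochemically allowed mode for four electrons, which joins the two diene termini (the future Cb and Cc) by a new σ bond. The closest known reaction type is the photochemical valence isomerisation of cyclohexa-1,3-dienes to bicyclo[2.2.0]hex-2-enes, for which this anhydride is the classical substrate on the way to the Dewar benzene skeleton. One ring is closed: the six-membered ring is bridged transannularly, so the same bond completes the cyclobutane (Ca, Cb, Cc, Cd) and the cyclobutene in a 4π-electrocyclic, disrotatory closure. The two new stereocentres (Cb, Cc) are forced cis to each other by disrotation and because a trans-fused bicyclo[2.2.0]hexene cannot exist; their position relative to the anhydride follows from the fold, expected away from the carbonyl groups. The selectivity needed is 4π closure over the conrotatory 6π ring opening that flexible cyclohexadienes prefer, and over hydrogen shift or aromatisation. The cis-fused anhydride secures it: it holds the diene planar and ties the two sp3 carbons together, so that ring opening would have to produce a nine-membered trienic anhydride containing an E double bond. No enantioselectivity is needed because 3 and 4 are both meso. Irradiation is stopped before full conversion and 4 is kept cold to limit secondary photolysis and thermal reversion.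

Step 4
Reactants: 4 bicyclo[2.2.0]hex-5-ene-2,3-dicarboxylic anhydride
Product: 5 (1R,2S,3R,4S)-3-(methoxycarbonyl)bicyclo[2.2.0]hex-5-ene-2-carboxylic acid (cis, both carboxyl groups exo)
Conditions: quinine (1.1 equiv), MeOH (3 equiv), toluene, −55 °C; then aq. HCl wash
Reagents that add atoms: methanol, CO
Why: Cinchona-alkaloid-mediated methanolysis of a meso cyclic anhydride, a known desymmetrisation for cyclobutane-fused and bicyclic succinic anhydrides; the alkaloid acts as chiral general base and selects one enantiotopic carbonyl. No stereocentre is made, but the acid-bearing carbon is now distinguished from the ester-bearing one, which fixes the absolute sense of everything that follows.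

Step 5
Reactants: 5 cis hemiester
Product: 6 (1R,2S,3S,4S)-3-(methoxycarbonyl)bicyclo[2.2.0]hex-5-ene-2-carboxylic acid (trans; acid exo, ester endo)
Conditions: NaOMe (4 equiv), MeOH, 55 °C; then aq. HCl, 0 °C
Reagents that add atoms: none
Why: Base epimerisation of a cis hemiester at the ester-bearing carbon, a known way to trans hemiesters without loss of enantiopurity; the carboxylate carbon cannot enolise under alkoxide, so only C3 inverts. Relief of the eclipsed cis carboxylate/ester pair should drive C3 to the trans arrangement, and methoxide in methanol makes transesterification degenerate.

Step 6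
Reactants: 6 trans hemiester
Product: 7 dimethyl (1R,2S,3S,4S)-bicyclo[2.2.0]hex-5-ene-2,3-dicarboxylate (trans)
Conditions: MeI, K2CO3, DMF, rt
Reagents that add atoms: iodomethane, CI
Why: SN2 O-methylation of the carboxylate. The acid/ester distinction has done its work once C3 is inverted, and the diester gives neutral, chromatographable intermediates that become C2-symmetric after ring cleavage; K2CO3 is too weak to enolise the esters.

Step 7
Reactants: 7 trans diester
Product: 10 dimethyl (1S,2S,3R,4R)-3,4-diformylcyclobutane-1,2-dicarboxylate (all-trans), via ozonide 8 (not isolated), via cis-dialdehyde 9 (not isolated)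
Conditions: O3, CH2Cl2, −78 °C; PPh3, −78 °C to rt; then DBU (0.2 equiv), rt
Reagents that add atoms: ozone, [O-][O+]=O
Why: Ozonolysis (Criegee mechanism) of the strained cis-alkene and phosphine reduction of the ozonide give both formyl groups cis. DBU then epimerises the formyl-bearing carbon that is cis to both neighbours, because the all-trans isomer is the only one with no cis-vicinal pair, while the ester α-hydrogens are not acidic enough to move. Ring opening by retro-Michael cleavage is disfavoured because the ring C–C bonds lie close to the nodal plane of the enolate π system, whose p orbital at the ring carbon stands perpendicular to the ring.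

Step 8
Reactants: 10 all-trans dialdehyde
Product: 11 dimethyl all-trans-3,4-bis[(dibenzylamino)methyl]cyclobutane-1,2-dicarboxylate
Conditions: Bn2NH (2.5 equiv), NaBH(OAc)3 (3 equiv), AcOH (cat.), ClCH2CH2Cl, rt
Reagents that add atoms: dibenzylamine, C(NCc1ccccc1)c1ccccc1
Why: Twofold reductive amination with a triacetoxyborohydride; a secondary amine cannot over-alkylate, cannot condense with the second aldehyde to a bicyclic pyrrolidine, and gives a tertiary amine that cannot lactamise. Any enamine-mediated epimerisation returns to the all-trans array, which is already the stable one.

Step 9
Reactants: 11 bis(dibenzylamine)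
Product: 12 dimethyl all-trans-3,4-bis(aminomethyl)cyclobutane-1,2-dicarboxylate dihydrochloride
Conditions: H2 (4 bar), Pd(OH)2/C, HCl (2.2 equiv), MeOH, rt
Reagents that add atoms: hydrogen chloride, Cl
Why: Hydrogenolysis of four N-benzyl groups; cyclobutanes and esters are untouched. Isolation as the salt keeps the primary amines from attacking the ester that is cis-1,3 to each of them.

Step 10
Reactants: 12 diamine dihydrochloride; 13 2-(trichloroacetyl)pyrrole
Product: 14 dimethyl all-trans-3,4-bis{[(1H-pyrrole-2-carbonyl)amino]methyl}cyclobutane-1,2-dicarboxylate
Conditions: 13 (2.2 equiv), Et3N (5 equiv), DMF, rt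
Reagents that add atoms: 2-(trichloroacetyl)pyrrole (second equivalent of 13), ClC(Cl)(Cl)C(=O)c1ccc[nH]1
Why: Haloform-type acyl transfer carried out twice: each freed primary amine attacks one molecule of the trichloromethyl ketone and chloroform leaves, so two equivalents of 13 are consumed, one per amide. No coupling reagent is needed, the pyrrole N–H stays unprotected, and acylation is faster than the strained bridged lactamisation.

Step 11
Reactants: 14 bis-amide diester
Product: 15 all-trans-3,4-bis{[(1H-pyrrole-2-carbonyl)amino]methyl}cyclobutane-1,2-dicarboxylic acid
Conditions: LiOH, THF/H2O, rt; then aq. HCl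
Reagents that add atoms: lithium hydroxide (hydroxide oxygen), [Li+].[OH-]
Why: Saponification of two methyl esters; the secondary pyrrole amides survive, and the α-carbons are already in their most stable arrangement.

Step 12
Reactants: 15 diacid
Product: 18 all-trans bis(chloromethyl ketone) (two C(=O)CH2Cl groups on Ca and Cd), via bis(isobutyl carbonic anhydride) 16 (not isolated), via bis(diazoketone) 17 (not isolated)
Conditions: iBuOCOCl, N-methylmorpholine, THF, −15 °C; CH2N2, Et2O, −15 to 0 °C; then HCl (4 M in dioxane), 0 °C
Reagents that add atoms: diazomethane, C=[N+]=[N-]; hydrogen chloride, Cl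
Why: Mixed-anhydride activation, acylation of diazomethane (first stage of the Arndt–Eistert sequence) and hydrochlorination of the diazoketone, the standard route to chloromethyl ketones from N-acylamino acids. The trans diacid cannot close to a cyclic anhydride, and amide and pyrrole N–H groups are inert to these reagents in the cold.

Step 13
Reactants: 18 bis(chloromethyl ketone)
Product: 20 all-trans bis(aminomethyl ketone) dihydrochloride, via bis(diformylamide) 19 (not isolated)
Conditions: NaN(CHO)2, MeCN, 35 °C; then HCl, MeOH, rt
Reagents that add atoms: sodium diformylamide, [Na+].O=C[N-]C=O; hydrogen chloride, Cl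
Why: Gabriel-type SN2 displacement by a non-basic ammonia equivalent, then acid methanolysis of the formyl groups. The aminoketone is kept as its salt so that it cannot self-condense to a dihydropyrazine.

Step 14
Reactants: 20 bis(aminomethyl ketone) dihydrochloride
Product: 21 target, N,N'-{[(1R,2R,3S,4S)-3,4-bis(2-amino-1H-imidazol-5-yl)cyclobutane-1,2-diyl]bis(methylene)}bis(1H-pyrrole-2-carboxamide)
Conditions: H2NCN (excess), H2O, pH 4–5, 95 °C; then aq. NaHCO3
Reagents that add atoms: cyanamide, NC#N
Why: Classical 2-aminoimidazole synthesis: each ammonium group adds to cyanamide to give a guanidine, which cyclises on the ketone and dehydrates. Only Ca and Cd are enolisable and they are already trans to both neighbours, so the configuration holds.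

## Compound list

1 | phthalic acid | OC(=O)c1ccccc1C(O)=O | starting material
2 | trans-1,2-dihydrophthalic acid (racemic) | OC(=O)[C@H]1C=CC=C[C@@H]1C(O)=O | intermediate
3 | cis-1,2-dihydrophthalic anhydride (meso) | O=C1OC(=O)[C@H]2[C@@H]1C=CC=C2 | intermediate
4 | bicyclo[2.2.0]hex-5-ene-2,3-dicarboxylic anhydride (meso, anhydride anti to the cyclobutene) | O=C1OC(=O)[C@H]2[C@@H]1[C@@H]1C=C[C@H]21 | intermediate
5 | (1R,2S,3R,4S)-3-(methoxycarbonyl)bicyclo[2.2.0]hex-5-ene-2-carboxylic acid (cis, exo,exo) | COC(=O)[C@H]1[C@@H](C(O)=O)[C@@H]2C=C[C@H]12 | intermediate
6 | (1R,2S,3S,4S)-3-(methoxycarbonyl)bicyclo[2.2.0]hex-5-ene-2-carboxylic acid (trans; acid exo, ester endo) | COC(=O)[C@@H]1[C@@H](C(O)=O)[C@@H]2C=C[C@H]12 | intermediate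
7 | dimethyl (1R,2S,3S,4S)-bicyclo[2.2.0]hex-5-ene-2,3-dicarboxylate (trans) | COC(=O)[C@@H]1[C@@H](C(=O)OC)[C@@H]2C=C[C@H]12 | intermediate
8 | ozonide of 7 (1,2,4-trioxolane bridging the two former alkene carbons; configuration at the two acetal carbons not defined) | COC(=O)[C@@H]1[C@@H](C(=O)OC)[C@@H]2C3OOC(O3)[C@H]12 | intermediate
9 | dimethyl 3,4-diformylcyclobutane-1,2-dicarboxylate, esters trans, formyl groups cis (C4 formyl cis to the C1 ester) | COC(=O)[C@@H]1[C@@H](C(=O)OC)[C@H](C=O)[C@@H]1C=O | intermediate
10 | dimethyl (1S,2S,3R,4R)-3,4-diformylcyclobutane-1,2-dicarboxylate (all-trans) | COC(=O)[C@@H]1[C@@H](C(=O)OC)[C@H](C=O)[C@H]1C=O | intermediate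
11 | dimethyl all-trans-3,4-bis[(dibenzylamino)methyl]cyclobutane-1,2-dicarboxylate (absolute series of 10) | COC(=O)[C@@H]1[C@@H](C(=O)OC)[C@H](CN(Cc2ccccc2)Cc2ccccc2)[C@H]1CN(Cc1ccccc1)Cc1ccccc1 | intermediate
12 | dimethyl all-trans-3,4-bis(aminomethyl)cyclobutane-1,2-dicarboxylate dihydrochloride | COC(=O)[C@@H]1[C@@H](C(=O)OC)[C@H](CN)[C@H]1CN.Cl.Cl | intermediate
13 | 2-(trichloroacetyl)pyrrole (2,2,2-trichloro-1-(1H-pyrrol-2-yl)ethan-1-one) | ClC(Cl)(Cl)C(=O)c1ccc[nH]1 | starting material
14 | dimethyl all-trans-3,4-bis{[(1H-pyrrole-2-carbonyl)amino]methyl}cyclobutane-1,2-dicarboxylate | COC(=O)[C@@H]1[C@@H](C(=O)OC)[C@H](CNC(=O)c2ccc[nH]2)[C@H]1CNC(=O)c1ccc[nH]1 | intermediate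
15 | all-trans-3,4-bis{[(1H-pyrrole-2-carbonyl)amino]methyl}cyclobutane-1,2-dicarboxylic acid | OC(=O)[C@@H]1[C@@H](C(O)=O)[C@H](CNC(=O)c2ccc[nH]2)[C@H]1CNC(=O)c1ccc[nH]1 | intermediate
16 | bis(isobutyl carbonic) mixed anhydride of 15 | CC(C)COC(=O)OC(=O)[C@@H]1[C@@H](C(=O)OC(=O)OCC(C)C)[C@H](CNC(=O)c2ccc[nH]2)[C@H]1CNC(=O)c1ccc[nH]1 | intermediate
17 | all-trans bis(diazoacetyl) compound (two C(=O)CHN2 groups on Ca and Cd) | [N-]=[N+]=CC(=O)[C@@H]1[C@@H](C(=O)C=[N+]=[N-])[C@H](CNC(=O)c2ccc[nH]2)[C@H]1CNC(=O)c1ccc[nH]1 | intermediate
18 | all-trans bis(chloroacetyl) compound (two C(=O)CH2Cl groups on Ca and Cd) | ClCC(=O)[C@@H]1[C@@H](C(=O)CCl)[C@H](CNC(=O)c2ccc[nH]2)[C@H]1CNC(=O)c1ccc[nH]1 | intermediate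
19 | all-trans bis[(diformylamino)acetyl] compound | O=CN(C=O)CC(=O)[C@@H]1[C@@H](C(=O)CN(C=O)C=O)[C@H](CNC(=O)c2ccc[nH]2)[C@H]1CNC(=O)c1ccc[nH]1 | intermediate
20 | all-trans bis(aminoacetyl) compound, dihydrochloride | NCC(=O)[C@@H]1[C@@H](C(=O)CN)[C@H](CNC(=O)c2ccc[nH]2)[C@H]1CNC(=O)c1ccc[nH]1.Cl.Cl | intermediate
21 | N,N'-{[(1R,2R,3S,4S)-3,4-bis(2-amino-1H-imidazol-5-yl)cyclobutane-1,2-diyl]bis(methylene)}bis(1H-pyrrole-2-carboxamide) | Nc1ncc([C@H]2[C@H](CNC(=O)c3ccc[nH]3)[C@@H](CNC(=O)c3ccc[nH]3)[C@@H]2c2cnc(N)[nH]2)[nH]1 | target

## Step count and least certain steps

Total step count: 14. Longest linear sequence: 14 steps (1 to 21); 13 is purchased.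

Step 3 (key step). The most likely failure is secondary photolysis of 4 at the short wavelength needed, together with thermal hydrogen shift or aromatisation of the diene and hydrolysis of either anhydride by traces of water, so that material is lost faster than the closure proceeds. Fallback: set out from 2 and esterify it (MeOH, catalytic H2SO4, rt) to dimethyl trans-1,2-dihydrophthalate F1, which is insensitive to moisture. Irradiating F1 in ether through a filter that cuts off the wavelengths absorbed by the isolated cyclobutene should bring about the same disrotatory closure and give the trans diester as a racemate, that is 7 together with its mirror image F2. Without the anhydride bridge, conrotatory opening to the triene is no longer blocked, so this closure is expected to be less clean. The triene can, however, reclose photochemically to F1, whereas the bicycle no longer absorbs and should accumulate. Chromatography on a chiral stationary phase then separates 7 from F2, and the route is rejoined at 7. This replaces desymmetrisation by resolution and makes steps 4 to 6 unnecessary.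

Step 5. The inversion may stop short of completion, because the ester moves to the concave face of the bicycle and enolisation next to a carboxylate is slow; prolonged heating could also erode enantiopurity through reversible anhydride formation. Fallback: replace thermodynamic by kinetic control. Starting from 5, LiN(iPr)2 (2.3 equiv, THF, −78 °C) gives the dilithium enolate-carboxylate F5. Protonating F5 with a hindered phenol and then aqueous HCl should deliver the proton to the convex face, which places the ester endo and gives 6, where the route is rejoined.

Step 4. The alkaloid may discriminate poorly between the two carbonyls of this compact, rigid tricycle, or open the other one. Fallback: open 4 without selectivity (MeOH, Et3N, rt) to the racemic hemiester, 5 together with its mirror image F3. Resolve by crystallising the 1-phenylethylammonium salt F4 of 5 (using the enantiomer of the amine found to make the salt of 5 the less soluble one) and acidify with aqueous HCl to return 5.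

Step 7. Ozone may over-oxidise the formyl groups, or reduction of the compact bicyclic ozonide 8 may be incomplete, leaving peroxide that destroys the aldehydes once base is added; the cis-dialdehyde 9 may also self-condense before it epimerises. Fallback: cleave the alkene in two non-peroxidic stages. Starting from 7, OsO4 (catalytic) with N-methylmorpholine N-oxide adds to the convex face to give the cis-diol F6. NaIO4 in aqueous THF cleaves F6 to 9, where the route is rejoined before the DBU treatment.

Step 12. Twofold activation may be incomplete, so that diazomethane merely esterifies the unactivated carboxyl, and the pyrrole rings may suffer during acidolysis of the diazoketone. Fallback: set out from 15 and treat it with carbonyldiimidazole to give the bis(acyl imidazolide) F7. Acylate the potassium nitronate of nitromethane (CH3NO2, KOtBu, THF; aq. HCl on work-up) with F7 to give the bis(nitromethyl ketone) F8. Hydrogenate F8 (H2, Pd/C, HCl, MeOH) to the aminoketone salt, rejoining the route at 20 and making step 13 unnecessary.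

Step 14. Annulation of one ketone may outrun the other, and at the temperature needed the free aminoketone may dimerise if the pH drifts upward. Fallback: set out from 18 and heat it with N-Boc-guanidine (excess, NaI, DMF), which alkylates and cyclodehydrates in one operation to give the bis(2-amino-1-Boc-imidazol-4-yl) compound F9. Trifluoroacetic acid removes both carbamates from F9, and neutralisation gives 21.

## Further compounds

F1 | step 3 | dimethyl trans-1,2-dihydrophthalate (racemic) | COC(=O)[C@H]1C=CC=C[C@@H]1C(=O)OC
F2 | step 3 | mirror image of 7, formed with 7 as the racemate | COC(=O)[C@H]1[C@H](C(=O)OC)[C@H]2C=C[C@@H]12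
F3 | step 4 | mirror image of 5, formed with 5 as the racemate | COC(=O)[C@@H]1[C@H](C(O)=O)[C@H]2C=C[C@@H]12
F4 | step 4 | 1-phenylethylammonium salt of 5 (hand of the amine not drawn) | COC(=O)[C@H]1[C@@H](C(O)=O)[C@@H]2C=C[C@H]12.CC(N)c1ccccc1
F5 | step 5 | dilithium enolate-carboxylate of 5 | COC([O-])=C1[C@@H](C([O-])=O)[C@@H]2C=C[C@H]12.[Li+].[Li+]
F6 | step 7 | dimethyl 5-exo,6-exo-dihydroxybicyclo[2.2.0]hexane-2,3-dicarboxylate (trans diester, from 7) | COC(=O)[C@@H]1[C@@H](C(=O)OC)[C@@H]2[C@@H](O)[C@@H](O)[C@H]12
F7 | step 12 | bis(acyl imidazolide) of 15 | O=C(n1ccnc1)[C@@H]2[C@@H](C(=O)n3ccnc3)[C@H](CNC(=O)c4ccc[nH]4)[C@H]2CNC(=O)c5ccc[nH]5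
F8 | step 12 | all-trans bis(nitroacetyl) compound | [O-][N+](=O)CC(=O)[C@@H]2[C@@H](C(=O)C[N+]([O-])=O)[C@H](CNC(=O)c4ccc[nH]4)[C@H]2CNC(=O)c5ccc[nH]5
F9 | step 14 | all-trans bis(2-amino-1-tert-butoxycarbonylimidazol-4-yl) compound | CC(C)(C)OC(=O)n1cc(nc1N)[C@@H]2[C@@H](c3cn(C(=O)OC(C)(C)C)c(N)n3)[C@H](CNC(=O)c4ccc[nH]4)[C@H]2CNC(=O)c5ccc[nH]5
A1 | alternative 1 | tert-butyl exo,exo-2-(benzyloxymethyl)-4-[1-(dimethylsulfamoyl)imidazol-4-yl]bicyclo[1.1.0]butane-1-carboxylate | CC(C)(C)OC(=O)[C@@]12[C@@H](COCc3ccccc3)[C@@H]1[C@H]2c1cn(S(=O)(=O)N(C)C)cn1
A2 | alternative 1 | tert-butyl (E)-3-(benzyloxymethyl)-2-diazo-5-[1-(dimethylsulfamoyl)imidazol-4-yl]pent-4-enoate | CC(C)(C)OC(=O)C(=[N+]=[N-])[C@@H](COCc1ccccc1)/C=C/c1cn(S(=O)(=O)N(C)C)cn1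
A3 | alternative 2 | 3,4-bis(1-tosylimidazol-4-yl)-N1,N2-di(quinolin-8-yl)cyclobutane-1,2-dicarboxamide, each heteroaryl cis to its neighbouring amide | Cc1ccc(cc1)S(=O)(=O)n1cnc(c1)[C@H]2[C@@H](C(=O)Nc3cccc4cccnc34)[C@H](C(=O)Nc3cccc4cccnc34)[C@@H]2c1cn(S(=O)(=O)c2ccc(C)cc2)cn1
A4 | alternative 2 | trans-N1,N2-di(quinolin-8-yl)cyclobutane-1,2-dicarboxamide | C1[C@@H](C(=O)Nc2cccc3cccnc23)[C@H](C(=O)Nc2cccc3cccnc23)C1
A5 | alternative 2 | 4-iodo-1-tosylimidazole | Cc1ccc(cc1)S(=O)(=O)n1cnc(I)c1
A6 | alternative 3 | dimethyl all-trans-3,4-bis(benzyloxymethyl)cyclobutane-1,2-dicarboxylate | COC(=O)[C@H]1[C@H](COCc2ccccc2)[C@@H](COCc2ccccc2)[C@@H]1C(=O)OC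
A7 | alternative 3 | dimethyl 3,4-bis(benzyloxymethyl)hexanedioate (C2-symmetric diastereomer) | COC(=O)C[C@H](COCc1ccccc1)[C@@H](COCc1ccccc1)CC(=O)OC
A8 | alternative 3 | trans-4,5-bis(benzyloxymethyl)cyclohexene | C1=CC[C@H](COCc2ccccc2)[C@@H](COCc2ccccc2)C1
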